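**Plan**

Cuts, in order: the 17 O-benzyl groups and both gallate ester C–O bonds. Then C3–H of the lower flavan, back to a C3 ketone with a labile C2. Then ring C of the lower flavan at C4–C4a and O1–C2, giving a chalcan-substituted phenol and a 2-acetoxycinnamaldehyde. Then the chalcan C1–C6 (ring A) bond, giving an aryl epoxide and an arene, and last the CH2–ring A′ bond.
Forward: the upper 1,3-diarylpropene chain is joined and epoxidised, ring A is attached to its benzylic carbon, and pyran ring C is built last on ring A in one operation. Ketone reduction, double galloylation and hydrogenolysis finish the route.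
Enabling feature: ring A is a phloroglucinol ring, so O1–C8a–C4a is a phenol oxygen next to a very nucleophilic ortho C–H (a 1,3-C,O-dinucleophile). C4–C3(O)–C2(ring B) is the skeleton of a 2-acyloxycinnamaldehyde (a 1,3-dielectrophile). Their condensation gives the 1-oxatriene O1=C8a–C4a=C4–C3=C2, which closes by oxa-6π electrocyclisation.
Only the oxygen para to the chalcan carbon is left free and the two ortho C–H are equivalent, so the annulation can give only the 6-linked flavan, which direct C8-selective substitution of a flavan does not give. Helpers: C4 at aldehyde level, C3 as enol acetate (ketone level), and TIPS on the future O1. All are removed later.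
Stereochemistry: both chalcan centres come from a Shi epoxidation of the E-alkene (reagent control) and anti opening at the benzylic carbon. C2 and C3 are set together by a catalyst-controlled dynamic kinetic resolution of the C2-labile flavan-3-one, where hydride anti to ring B gives 2,3-cis.

Key step: step 10

Assumption: the four benzyl-protected building blocks (aldehyde, tribenzyloxybenzene, dibenzyloxyphenol, tribenzylgallic acid) are taken as purchasable; the ruthenium catalyst enantiomer in step 11 is the one that converts 2-phenylcyclohexanone into (1R,2R)-cis-2-phenylcyclohexanol, the spatial analogue of (2R,3R), and the mirror-image catalyst is used if correlation shows the opposite sense.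

**Step 1**
Reactants: 1 3,4,5-tris(benzyloxy)benzaldehyde
Product: 2 (±)-1-[3,4,5-tris(benzyloxy)phenyl]prop-2-en-1-ol
Conditions: CH2=CHMgBr, THF, 0 °C; then water
Reagents that add atoms: vinylmagnesium bromide, C=C[Mg]Br
Why: Grignard 1,2-addition to a non-enolisable aldehyde; the carbinol centre is racemic on purpose because ionisation in step 2 erases it.

**Step 2**
Reactants: 2 (±)-1-[3,4,5-tris(benzyloxy)phenyl]prop-2-en-1-ol; 3 1,3,5-tris(benzyloxy)benzene
Product: 4 (E)-1-[3,4,5-tris(benzyloxy)phenyl]-3-[2,4,6-tris(benzyloxy)phenyl]prop-1-ene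
Conditions: H2SO4 on SiO2 (cat.), 3 (2 equiv), CH2Cl2, 0 °C to rt
Reagents that add atoms: none
Why: Friedel–Crafts allylation: acid ionises 2 to the aryl-stabilised cinnamyl cation, which the symmetric arene 3 (one kind of C–H, used in excess) captures at the unhindered primary terminus with retention of styrene conjugation, so the E-1,3-diarylpropene should form.

**Step 3**
Reactants: 4 (E)-1-[3,4,5-tris(benzyloxy)phenyl]-3-[2,4,6-tris(benzyloxy)phenyl]prop-1-ene
Product: 5 (2R,3R)-2-[3,4,5-tris(benzyloxy)phenyl]-3-[2,4,6-tris(benzyloxy)benzyl]oxirane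
Conditions: D-fructose-derived Shi ketone (0.3 equiv), Oxone (KHSO5), K2CO3, Bu4NHSO4 (cat.), MeCN–dimethoxymethane/aq. Na2B4O7–Na2EDTA buffer, 0 °C
Reagents that add atoms: potassium peroxymonosulfate KHSO5 (active component of Oxone), [K+].[O-]S(=O)(=O)OO
Why: Shi epoxidation: the dioxirane of the D-fructose ketone meets trans-β-alkylstyrenes through the spiro transition state and gives the (R,R)-epoxide, which sets both chalcan centres by reagent control, while the basic buffer protects the acid-labile aryl epoxide.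

**Step 4**
Reactants: 6 3,5-bis(benzyloxy)phenol
Product: 7 [3,5-bis(benzyloxy)phenoxy]triisopropylsilane
Conditions: TIPSCl, imidazole, DMF, rt
Reagents that add atoms: chlorotriisopropylsilane, CC(C)[Si](Cl)(C(C)C)C(C)C
Why: Standard phenol silylation; the bulky silyl group marks the future O1 and screens the two ring positions ortho to it.

**Step 5**
Reactants: 5 (2R,3R)-2-[3,4,5-tris(benzyloxy)phenyl]-3-[2,4,6-tris(benzyloxy)benzyl]oxirane; 7 [3,5-bis(benzyloxy)phenoxy]triisopropylsilane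
Product: 8 (1R,2R)-1-[2,6-bis(benzyloxy)-4-(triisopropylsilyloxy)phenyl]-1-[3,4,5-tris(benzyloxy)phenyl]-3-[2,4,6-tris(benzyloxy)phenyl]propan-2-ol
Conditions: 7 (3 equiv), HFIP–CH2Cl2 1:4, slow addition of 5, 0 °C
Reagents that add atoms: none
Why: Friedel–Crafts alkylation of an electron-rich arene by an aryl epoxide under hydrogen-bond activation by HFIP: the benzylic C–O bond is attacked from the back, so C1 forms with inversion (1R) while C2 keeps its oxygen (2R), and the TIPS group should steer substitution to the carbon between the two benzyloxy groups.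

**Step 6**
Reactants: 8 (1R,2R)-1-[2,6-bis(benzyloxy)-4-(triisopropylsilyloxy)phenyl]-1-[3,4,5-tris(benzyloxy)phenyl]-3-[2,4,6-tris(benzyloxy)phenyl]propan-2-ol
Product: 9 (1R,2R)-1-[2,6-bis(benzyloxy)-4-hydroxyphenyl]-1-[3,4,5-tris(benzyloxy)phenyl]-3-[2,4,6-tris(benzyloxy)phenyl]propan-2-ol
Conditions: Bu4NF, AcOH (1:1), THF, 0 °C
Reagents that add atoms: none
Why: Buffered fluoride desilylation frees only the phenol para to the chalcan carbon and leaves benzyl ethers and both stereocentres untouched.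

**Step 7**
Reactants: 1 3,4,5-tris(benzyloxy)benzaldehyde
Product: 10 (±)-1-[3,4,5-tris(benzyloxy)phenyl]prop-2-yn-1-ol
Conditions: HC≡CMgBr, THF, 0 °C; then water
Reagents that add atoms: ethynylmagnesium bromide, C#C[Mg]Br
Why: Grignard 1,2-addition; the racemic carbinol centre disappears in step 9.

**Step 8**
Reactants: 10 (±)-1-[3,4,5-tris(benzyloxy)phenyl]prop-2-yn-1-ol
Product: 11 (±)-1-[3,4,5-tris(benzyloxy)phenyl]prop-2-yn-1-yl acetate
Conditions: Ac2O, Et3N, DMAP (cat.), CH2Cl2, 0 °C to rt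
Reagents that add atoms: acetic anhydride, CC(=O)OC(C)=O
Why: DMAP-catalysed acetylation installs the migrating carboxylate.

**Step 9**
Reactants: 11 (±)-1-[3,4,5-tris(benzyloxy)phenyl]prop-2-yn-1-yl acetate
Product: 12 (Z)-2-acetoxy-3-[3,4,5-tris(benzyloxy)phenyl]prop-2-enal
Conditions: IPrAuNTf2 (5 mol %), 8-methylquinoline N-oxide (1.5 equiv), 1,2-dichloroethane, rt
Reagents that add atoms: 8-methylquinoline N-oxide, Cc1cccc2ccc[n+]([O-])c12
Why: Gold-catalysed oxidative rearrangement of a propargylic carboxylate: 1,2-acyloxy migration on the π-activated terminal alkyne gives a vinyl gold carbenoid whose carbene carbon the N-oxide oxidises to the formyl group, which moves the ester oxygen from the future C2 to C3 and should give the conjugated Z-enal.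

**Step 10**
Reactants: 9 (1R,2R)-1-[2,6-bis(benzyloxy)-4-hydroxyphenyl]-1-[3,4,5-tris(benzyloxy)phenyl]-3-[2,4,6-tris(benzyloxy)phenyl]propan-2-ol; 12 (Z)-2-acetoxy-3-[3,4,5-tris(benzyloxy)phenyl]prop-2-enal
Product: 15 5,7-bis(benzyloxy)-6-{(1R,2R)-2-hydroxy-1-[3,4,5-tris(benzyloxy)phenyl]-3-[2,4,6-tris(benzyloxy)phenyl]propyl}-2-[3,4,5-tris(benzyloxy)phenyl]-2H-chromen-3-yl acetate (both C2 epimers), via benzodioxaborin 13 (not isolated), via vinyl ortho-quinone methide 14 (not isolated)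
Conditions: 12 (1.5 equiv), PhB(OH)2 (2 equiv), AcOH (10 equiv), toluene, reflux, Dean–Stark trap
Reagents that add atoms: none
Why: PhB(OH)2 condenses with the only free phenol of 9 (the future O1) and with the formyl group of 12, so the ortho carbon C4a attacks the aldehyde carbon inside a six-membered boron-bound transition state (C4–C4a bond) to give dioxaborin 13, which at reflux loses PhBO in a retro-hetero-Diels–Alder step to the vinyl ortho-quinone methide 14, whose 1-oxatriene O1=C8a–C4a=C4–C3=C2 closes by a thermal disrotatory oxa-6π electrocyclisation (O1–C2 bond) driven by rearomatisation of ring A. The closest known reaction type is the boronic acid or metal phenoxide mediated condensation of phenols with α,β-unsaturated aldehydes to 2H-chromenes, which includes cinnamaldehydes giving flav-3-enes, a formal (3+3) annulation. Ring C is the only ring closed, and it closes in the pericyclic 6π mode rather than by an ionic exo or endo attack. The only lasting new stereocentre is C2: nothing controls the sense of disrotation, both epimers are expected, and this is accepted because C2 becomes the acidic α-carbon of ketone 16 and is set in step 11 (the C4 carbinol centre of 13 vanishes in 14). Three selectivities are needed: ring A over the equally electron-rich ring A′ (only ring A has a free OH to carry boron), 1,2- over 1,4-addition to the enal (the template delivers C4a to the carbonyl carbon, and the β-carbon is hindered and deactivated by the donor ring B), and 6- over 8-linkage (only the oxygen para to the chalcan carbon is free, O5 and O7 are benzylated, and the two ortho C–H positions interconvert by rotation about the ring A–chalcan bond). The acetoxy group rides in on C3, so the ring construction itself places the C3 oxygen at the ketone level needed next.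

**Step 11**
Reactants: 15 5,7-bis(benzyloxy)-6-{(1R,2R)-2-hydroxy-1-[3,4,5-tris(benzyloxy)phenyl]-3-[2,4,6-tris(benzyloxy)phenyl]propyl}-2-[3,4,5-tris(benzyloxy)phenyl]-2H-chromen-3-yl acetate
Product: 17 (2R,3R)-5,7-bis(benzyloxy)-6-{(1R,2R)-2-hydroxy-1-[3,4,5-tris(benzyloxy)phenyl]-3-[2,4,6-tris(benzyloxy)phenyl]propyl}-2-[3,4,5-tris(benzyloxy)phenyl]chroman-3-ol, via flavan-3-one 16 (not isolated)
Conditions: RuCl2[(R)-Xyl-SDP][(S,S)-DPEN] (1 mol %), KOtBu (0.3 equiv), H2 (50 atm), iPrOH–toluene 2:1, rt, degassed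
Reagents that add atoms: none
Why: Proposed new method: catalytic KOtBu in iPrOH first transesterifies the enol acetate to flavan-3-one 16, whose C2–H (α to C=O, benzylic, α to O1) is acidic enough for fast epimerisation through the enolate, while the chiral RuH2(diphosphine)(diamine) species transfers hydride and proton outer-sphere to C3 of the (2R) epimer faster than to the (2S) epimer and from the face anti to the pseudoaxial ring B, so C2 (R) and C3 (R, 2,3-cis) are set together under catalyst control; the closest known reaction type is the Noyori-type asymmetric hydrogenation of racemic 2-arylcycloalkanones to cis-2-arylcycloalkanols by dynamic kinetic resolution, which has not been shown on 2-arylchroman-3-ones.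

**Step 12**
Reactants: 17 (2R,3R)-5,7-bis(benzyloxy)-6-{(1R,2R)-2-hydroxy-1-[3,4,5-tris(benzyloxy)phenyl]-3-[2,4,6-tris(benzyloxy)phenyl]propyl}-2-[3,4,5-tris(benzyloxy)phenyl]chroman-3-ol; 18 3,4,5-tris(benzyloxy)benzoic acid
Product: 19 heptadeca-O-benzyl ether of the target (17 esterified at both secondary hydroxyls by 3,4,5-tris(benzyloxy)benzoyl)
Conditions: 18 (3 equiv), DCC (3 equiv), DMAP (0.5 equiv), CH2Cl2, rt to reflux
Reagents that add atoms: none
Why: Double Steglich esterification: the two secondary alcohols are the only acylable groups left, and acylation at oxygen does not touch the four stereocentres.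

**Step 13**
Reactants: 19 heptadeca-O-benzyl ether of the target
Product: 20 CNP0240551.1, (2R,3R)-5,7-dihydroxy-6-{(1R,2R)-2-(galloyloxy)-1-(3,4,5-trihydroxyphenyl)-3-(2,4,6-trihydroxyphenyl)propyl}-2-(3,4,5-trihydroxyphenyl)chroman-3-yl gallate
Conditions: H2 (1 atm), Pd(OH)2/C, THF–MeOH 1:1, rt; filtration under argon
Reagents that add atoms: none
Why: Global hydrogenolysis of aryl benzyl ethers under neutral conditions, the usual last step for galloylated flavan-3-ols, leaves the esters, the C2–O1 bond and all stereocentres intact.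

**Compound list**

1 | 3,4,5-tris(benzyloxy)benzaldehyde | O=Cc1cc(OCc2ccccc2)c(OCc2ccccc2)c(OCc2ccccc2)c1 | starting material
2 | (±)-1-[3,4,5-tris(benzyloxy)phenyl]prop-2-en-1-ol | C=CC(O)c1cc(OCc2ccccc2)c(OCc2ccccc2)c(OCc2ccccc2)c1 | intermediate
3 | 1,3,5-tris(benzyloxy)benzene | c1(OCc2ccccc2)cc(OCc2ccccc2)cc(OCc2ccccc2)c1 | starting material
4 | (E)-1-[3,4,5-tris(benzyloxy)phenyl]-3-[2,4,6-tris(benzyloxy)phenyl]prop-1-ene | C(/C=C/c1cc(OCc2ccccc2)c(OCc2ccccc2)c(OCc2ccccc2)c1)c1c(OCc2ccccc2)cc(OCc2ccccc2)cc1OCc1ccccc1 | intermediate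
5 | (2R,3R)-2-[3,4,5-tris(benzyloxy)phenyl]-3-[2,4,6-tris(benzyloxy)benzyl]oxirane | O(Cc1ccccc1)c1cc(cc(OCc2ccccc2)c1OCc1ccccc1)[C@H]1O[C@@H]1Cc1c(OCc2ccccc2)cc(OCc2ccccc2)cc1OCc1ccccc1 | intermediate
6 | 3,5-bis(benzyloxy)phenol | Oc1cc(OCc2ccccc2)cc(OCc2ccccc2)c1 | starting material
7 | [3,5-bis(benzyloxy)phenoxy]triisopropylsilane | CC(C)[Si](Oc1cc(OCc2ccccc2)cc(OCc2ccccc2)c1)(C(C)C)C(C)C | intermediate
8 | (1R,2R)-1-[2,6-bis(benzyloxy)-4-(triisopropylsilyloxy)phenyl]-1-[3,4,5-tris(benzyloxy)phenyl]-3-[2,4,6-tris(benzyloxy)phenyl]propan-2-ol | O[C@H](Cc1c(OCc2ccccc2)cc(OCc2ccccc2)cc1OCc1ccccc1)[C@H](c1cc(OCc2ccccc2)c(OCc2ccccc2)c(OCc2ccccc2)c1)c1c(OCc2ccccc2)cc(O[Si](C(C)C)(C(C)C)C(C)C)cc1OCc1ccccc1 | intermediate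
9 | (1R,2R)-1-[2,6-bis(benzyloxy)-4-hydroxyphenyl]-1-[3,4,5-tris(benzyloxy)phenyl]-3-[2,4,6-tris(benzyloxy)phenyl]propan-2-ol | O[C@H](Cc1c(OCc2ccccc2)cc(OCc2ccccc2)cc1OCc1ccccc1)[C@H](c1cc(OCc2ccccc2)c(OCc2ccccc2)c(OCc2ccccc2)c1)c1c(OCc2ccccc2)cc(O)cc1OCc1ccccc1 | intermediate
10 | (±)-1-[3,4,5-tris(benzyloxy)phenyl]prop-2-yn-1-ol | C#CC(O)c1cc(OCc2ccccc2)c(OCc2ccccc2)c(OCc2ccccc2)c1 | intermediate
11 | (±)-1-[3,4,5-tris(benzyloxy)phenyl]prop-2-yn-1-yl acetate | C#CC(OC(C)=O)c1cc(OCc2ccccc2)c(OCc2ccccc2)c(OCc2ccccc2)c1 | intermediate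
12 | (Z)-2-acetoxy-3-[3,4,5-tris(benzyloxy)phenyl]prop-2-enal | O=C/C(OC(C)=O)=C/c1cc(OCc2ccccc2)c(OCc2ccccc2)c(OCc2ccccc2)c1 | intermediate
13 | 2-phenyl-4H-1,3,2-benzodioxaborin from 9, 12 and PhB(OH)2 (C4 bears the 1-acetoxy-2-arylvinyl group) | O[C@H](Cc1c(OCc2ccccc2)cc(OCc2ccccc2)cc1OCc1ccccc1)[C@H](c1cc(OCc2ccccc2)c(OCc2ccccc2)c(OCc2ccccc2)c1)c1c(OCc3ccccc3)cc2c(c1OCc1ccccc1)C(/C(OC(C)=O)=C/c1cc(OCc3ccccc3)c(OCc3ccccc3)c(OCc3ccccc3)c1)OB(c1ccccc1)O2 | intermediate
14 | vinyl ortho-quinone methide (ring A dearomatised, C8a=O, C4a=C4–C3(OAc)=C2H–aryl) | O[C@H](Cc1c(OCc2ccccc2)cc(OCc2ccccc2)cc1OCc1ccccc1)[C@H](c1cc(OCc2ccccc2)c(OCc2ccccc2)c(OCc2ccccc2)c1)C1=C(OCc2ccccc2)C(=C/C(OC(C)=O)=C/c2cc(OCc3ccccc3)c(OCc3ccccc3)c(OCc3ccccc3)c2)C(=O)C=C1OCc1ccccc1 | intermediate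
15 | 5,7-bis(benzyloxy)-6-{(1R,2R)-2-hydroxy-1-[3,4,5-tris(benzyloxy)phenyl]-3-[2,4,6-tris(benzyloxy)phenyl]propyl}-2-[3,4,5-tris(benzyloxy)phenyl]-2H-chromen-3-yl acetate (both C2 epimers) | O[C@H](Cc1c(OCc2ccccc2)cc(OCc2ccccc2)cc1OCc1ccccc1)[C@H](c1cc(OCc2ccccc2)c(OCc2ccccc2)c(OCc2ccccc2)c1)c1c(OCc3ccccc3)cc2c(c1OCc1ccccc1)C=C(OC(C)=O)C(c1cc(OCc3ccccc3)c(OCc3ccccc3)c(OCc3ccccc3)c1)O2 | intermediate
16 | corresponding 2-arylchroman-3-one (C2 epimers in equilibrium) | O[C@H](Cc1c(OCc2ccccc2)cc(OCc2ccccc2)cc1OCc1ccccc1)[C@H](c1cc(OCc2ccccc2)c(OCc2ccccc2)c(OCc2ccccc2)c1)c1c(OCc3ccccc3)cc2c(c1OCc1ccccc1)CC(=O)C(c1cc(OCc3ccccc3)c(OCc3ccccc3)c(OCc3ccccc3)c1)O2 | intermediate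
17 | (2R,3R)-5,7-bis(benzyloxy)-6-{(1R,2R)-2-hydroxy-1-[3,4,5-tris(benzyloxy)phenyl]-3-[2,4,6-tris(benzyloxy)phenyl]propyl}-2-[3,4,5-tris(benzyloxy)phenyl]chroman-3-ol | O[C@H](Cc1c(OCc2ccccc2)cc(OCc2ccccc2)cc1OCc1ccccc1)[C@H](c1cc(OCc2ccccc2)c(OCc2ccccc2)c(OCc2ccccc2)c1)c1c(OCc3ccccc3)cc2c(c1OCc1ccccc1)C[C@@H](O)[C@@H](c1cc(OCc3ccccc3)c(OCc3ccccc3)c(OCc3ccccc3)c1)O2 | intermediate
18 | 3,4,5-tris(benzyloxy)benzoic acid | OC(=O)c1cc(OCc2ccccc2)c(OCc2ccccc2)c(OCc2ccccc2)c1 | starting material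
19 | heptadeca-O-benzyl ether of the target | O=C(O[C@H](Cc1c(OCc2ccccc2)cc(OCc2ccccc2)cc1OCc1ccccc1)[C@H](c1cc(OCc2ccccc2)c(OCc2ccccc2)c(OCc2ccccc2)c1)c1c(OCc3ccccc3)cc2c(c1OCc1ccccc1)C[C@@H](OC(=O)c1cc(OCc3ccccc3)c(OCc3ccccc3)c(OCc3ccccc3)c1)[C@@H](c1cc(OCc3ccccc3)c(OCc3ccccc3)c(OCc3ccccc3)c1)O2)c1cc(OCc2ccccc2)c(OCc2ccccc2)c(OCc2ccccc2)c1 | intermediate
20 | CNP0240551.1 | O=C(O[C@H](Cc1c(O)cc(O)cc1O)[C@H](c1cc(O)c(O)c(O)c1)c1c(O)cc2c(c1O)C[C@@H](OC(=O)c1cc(O)c(O)c(O)c1)[C@@H](c1cc(O)c(O)c(O)c1)O2)c1cc(O)c(O)c(O)c1 | target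

Total steps: 13. Longest linear sequence: 9 steps (1, 2, 3, 5, 6, 10, 11, 12, 13).

**Steps most likely to fail**

Step 11. The catalyst may discriminate poorly between the two interconverting C2 epimers, or epimerisation may be slow relative to reduction. The fallback sets out from 15. K2CO3 in MeOH–THF at 0 °C cleaves the enol acetate, and ketone 16 is isolated. LiBH(s-Bu)3 in THF at −78 °C, the known reduction of flavan-3-ones anti to ring B, converts both epimers into 2,3-cis alcohols: 17 and the (2S,3S)-flavan-3-ol diastereomer F1. The enantiopure upper unit makes these two diastereomers, so they are separated by chromatography. The route is rejoined at 17.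

Step 5. Substitution may occur ortho to the silyl ether. An ortho benzyloxy oxygen of ring A′ may participate, or the epoxide may ionise to a free benzylic cation and lose the anti course. The fallback sets out from 5 and uses a symmetric, far more reactive nucleophile, so capture outruns these processes and no regiochemical question arises. Phloroglucinol (5 equiv) with Sc(OTf)3 (5 mol %) in THF at 0 °C gives the ring A triol F2. TIPSCl (1 equiv) and imidazole silylate the one unhindered hydroxyl, para to the chalcan carbon, to give the mono-TIPS ether F3. BnBr and K2CO3 in dry acetone benzylate the two flanking phenols. The route is rejoined at 8.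

Step 10. Hydroxyalkylation of the crowded phenol may be slow, the enol acetate may be lost at reflux, or the quinone methide may oligomerise. The fallback sets out from 9 and 1 and builds ring C from different bonds. MgCl2, Et3N and paraformaldehyde in MeCN at reflux (phenol-directed ortho-formylation) give the salicylaldehyde F4. A Henry condensation of 1 with MeNO2 (NH4OAc, AcOH) gives the nitrostyrene F5. DABCO joins F4 and F5 by oxa-Michael addition, Henry reaction and dehydration to the 3-nitro-2H-chromene F6. Fe in AcOH–THF–water converts the conjugated nitroalkene reductively into the ketone. The route is rejoined at 16, which is then hydrogenated as in step 11.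

**Further compounds**

F1 | step 11 | (2S,3S)-5,7-bis(benzyloxy)-6-{(1R,2R)-2-hydroxy-1-[3,4,5-tris(benzyloxy)phenyl]-3-[2,4,6-tris(benzyloxy)phenyl]propyl}-2-[3,4,5-tris(benzyloxy)phenyl]chroman-3-ol | O[C@H](Cc1c(OCc2ccccc2)cc(OCc2ccccc2)cc1OCc1ccccc1)[C@H](c1cc(OCc2ccccc2)c(OCc2ccccc2)c(OCc2ccccc2)c1)c1c(OCc3ccccc3)cc2c(c1OCc1ccccc1)C[C@H](O)[C@H](c1cc(OCc3ccccc3)c(OCc3ccccc3)c(OCc3ccccc3)c1)O2
F2 | step 5 | (1R,2R)-1-(2,4,6-trihydroxyphenyl)-1-[3,4,5-tris(benzyloxy)phenyl]-3-[2,4,6-tris(benzyloxy)phenyl]propan-2-ol | O[C@H](Cc1c(OCc2ccccc2)cc(OCc2ccccc2)cc1OCc1ccccc1)[C@H](c1cc(OCc2ccccc2)c(OCc2ccccc2)c(OCc2ccccc2)c1)c1c(O)cc(O)cc1O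
F3 | step 5 | (1R,2R)-1-[2,6-dihydroxy-4-(triisopropylsilyloxy)phenyl]-1-[3,4,5-tris(benzyloxy)phenyl]-3-[2,4,6-tris(benzyloxy)phenyl]propan-2-ol | O[C@H](Cc1c(OCc2ccccc2)cc(OCc2ccccc2)cc1OCc1ccccc1)[C@H](c1cc(OCc2ccccc2)c(OCc2ccccc2)c(OCc2ccccc2)c1)c1c(O)cc(O[Si](C(C)C)(C(C)C)C(C)C)cc1O
F4 | step 10 | 2,4-bis(benzyloxy)-6-hydroxy-3-{(1R,2R)-2-hydroxy-1-[3,4,5-tris(benzyloxy)phenyl]-3-[2,4,6-tris(benzyloxy)phenyl]propyl}benzaldehyde | O[C@H](Cc1c(OCc2ccccc2)cc(OCc2ccccc2)cc1OCc1ccccc1)[C@H](c1cc(OCc2ccccc2)c(OCc2ccccc2)c(OCc2ccccc2)c1)c1c(OCc2ccccc2)cc(O)c(C=O)c1OCc1ccccc1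
F5 | step 10 | (E)-1,2,3-tris(benzyloxy)-5-(2-nitrovinyl)benzene | O=[N+]([O-])/C=C/c1cc(OCc2ccccc2)c(OCc2ccccc2)c(OCc2ccccc2)c1
F6 | step 10 | 5,7-bis(benzyloxy)-6-{(1R,2R)-2-hydroxy-1-[3,4,5-tris(benzyloxy)phenyl]-3-[2,4,6-tris(benzyloxy)phenyl]propyl}-3-nitro-2-[3,4,5-tris(benzyloxy)phenyl]-2H-chromene (both C2 epimers) | O[C@H](Cc1c(OCc2ccccc2)cc(OCc2ccccc2)cc1OCc1ccccc1)[C@H](c1cc(OCc2ccccc2)c(OCc2ccccc2)c(OCc2ccccc2)c1)c1c(OCc3ccccc3)cc2c(c1OCc1ccccc1)C=C([N+](=O)[O-])C(c1cc(OCc3ccccc3)c(OCc3ccccc3)c(OCc3ccccc3)c1)O2
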